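**Strategy.** Everything rests on disconnecting the bond between the alkene CH and the methyl-bearing carbon on C2 of the right-hand 4-pyranone. That carbon is exocyclic to the ring's C2=C3–C4=O enone, so a radical there is stabilised like a benzylic one. A nickel/bis(oxazoline)-catalysed enantioconvergent reductive cross-coupling therefore joins an (E)-alkenyl bromide (left half, acetate in place) with a stereorandom secondary chloride (right half): one operation forms the bond, sets its stereocentre under catalyst control and keeps the alkene geometry. Both precursors are silyl-protected pyranones made by acylating a β-diketone dianion and cyclodehydrating the triketone; their stereocentres come from a β-ketoimide aldol/reduction and a Fráter–Seebach methylation.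

Key step: step 20

Assumption: 4-methylheptane-3,5-dione and methyl (S)-3-hydroxypentanoate are taken as purchasable, and the ligand antipode in step 20 is the one that delivers the R centre.

**Left half (steps 1–13)**

Step 1
Reactants: 1 (R)-4-benzyl-3-propionyloxazolidin-2-one; 2 propanal
Product: 3 (R)-4-benzyl-3-[(2R,3S)-3-hydroxy-2-methylpentanoyl]oxazolidin-2-one
Conditions: Bu2BOTf, Et3N, CH2Cl2, 0 °C; 2, −78 → 0 °C; H2O2, MeOH, pH 7 buffer
Reagents that add atoms: none
Why: Evans syn aldol; the (Z)-boron enolate reacts through a Zimmerman–Traxler chair on the face dictated by the (R)-benzyl auxiliary, which should set the (2R) methyl centre.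

Step 2
Reactants: 3 (R)-4-benzyl-3-[(2R,3S)-3-hydroxy-2-methylpentanoyl]oxazolidin-2-one
Product: 4 (R)-4-benzyl-3-[(R)-2-methyl-3-oxopentanoyl]oxazolidin-2-one
Conditions: SO3·pyridine, DMSO, Et3N, CH2Cl2, −5 °C
Reagents that add atoms: none
Why: Parikh–Doering oxidation; the β-ketoimide resists enolisation toward C2 (A1,3 strain), so the methyl centre should survive.

Step 3
Reactants: 5 prop-2-yn-1-ol
Product: 6 (E)-3-bromo-2-methylprop-2-en-1-ol
Conditions: AlMe3 (3 equiv), Cp2ZrCl2 (0.25 equiv), CH2Cl2, 0 °C → rt; then NBS, THF, −30 → 0 °C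
Reagents that add atoms: trimethylaluminium C[Al](C)C; N-bromosuccinimide O=C1CCC(=O)N1Br
Why: Negishi zirconium-catalysed carboalumination adds Me and Al syn (Me to the internal carbon), and bromodealumination with retention should give the E bromide.

Step 4
Reactants: 6 (E)-3-bromo-2-methylprop-2-en-1-ol
Product: 7 (E)-3-bromo-2-methylprop-2-enal
Conditions: MnO2, CH2Cl2, rt
Reagents that add atoms: none
Why: Allylic oxidation with MnO2 stops at the aldehyde and should not isomerise the alkene.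

Step 5
Reactants: 4 (R)-4-benzyl-3-[(R)-2-methyl-3-oxopentanoyl]oxazolidin-2-one; 7 (E)-3-bromo-2-methylprop-2-enal
Product: 8 (R)-4-benzyl-3-[(2R,4S,5S,E)-7-bromo-5-hydroxy-2,4,6-trimethyl-3-oxohept-6-enoyl]oxazolidin-2-one
Conditions: Sn(OTf)2, Et3N, CH2Cl2, −20 °C; then 7, −78 → −20 °C
Reagents that add atoms: none
Why: Evans β-ketoimide tin(II) aldol; the (Z)-tin enolate forms at the ethyl ketone side and the C2 methyl centre should direct the 2,4-anti-4,5-syn adduct.

Step 6
Reactants: 8 (R)-4-benzyl-3-[(2R,4S,5S,E)-7-bromo-5-hydroxy-2,4,6-trimethyl-3-oxohept-6-enoyl]oxazolidin-2-one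
Product: 9 (R)-4-benzyl-3-[(2R,3R,4R,5S,E)-7-bromo-3,5-dihydroxy-2,4,6-trimethylhept-6-enoyl]oxazolidin-2-one
Conditions: Zn(BH4)2, CH2Cl2/Et2O, −78 → −20 °C
Reagents that add atoms: none
Why: Chelation-controlled (hydroxyl-directed) reduction; zinc bridges the C5 oxygen and the ketone and external hydride delivery should give the 1,3-syn diol.

Step 7
Reactants: 9 (R)-4-benzyl-3-[(2R,3R,4R,5S,E)-7-bromo-3,5-dihydroxy-2,4,6-trimethylhept-6-enoyl]oxazolidin-2-one
Product: 11 (3R,4R,5S,6S)-6-[(E)-1-bromoprop-1-en-2-yl]-3,5-dimethyl-4-(triethylsilyloxy)tetrahydro-2H-pyran-2-one, via (3R,4R,5R,6S)-6-[(E)-1-bromoprop-1-en-2-yl]-4-hydroxy-3,5-dimethyltetrahydro-2H-pyran-2-one 10 (not isolated)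
Conditions: Et3N, DMAP (cat.), CH2Cl2, rt; then 2,6-lutidine, TESOTf, −78 °C
Reagents that add atoms: triethylsilyl trifluoromethanesulfonate CC[Si](CC)(CC)OS(=O)(=O)C(F)(F)F
Why: Lactonisation (intramolecular acyl transfer) of the δ-hydroxy imide releases the auxiliary and ties up only the allylic oxygen, so silylation should mark the other hydroxyl alone.

Step 8
Reactants: 11 (3R,4R,5S,6S)-6-[(E)-1-bromoprop-1-en-2-yl]-3,5-dimethyl-4-(triethylsilyloxy)tetrahydro-2H-pyran-2-one
Product: 12 (2R,3R,4S,5S,E)-7-bromo-5-hydroxy-N-methoxy-N,2,4,6-tetramethyl-3-(triethylsilyloxy)hept-6-enamide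
Conditions: MeONHMe·HCl, AlMe3, CH2Cl2, 0 °C → rt
Reagents that add atoms: N,O-dimethylhydroxylamine hydrochloride CNOC.Cl
Why: Weinreb aminolysis of the lactone with the aluminium amide opens the ring without touching the α-centre; the product is used at once to avoid relactonisation.

Step 9
Reactants: 12 (2R,3R,4S,5S,E)-7-bromo-5-hydroxy-N-methoxy-N,2,4,6-tetramethyl-3-(triethylsilyloxy)hept-6-enamide
Product: 13 (2R,3R,4R,5S,E)-7-bromo-5-(tert-butyldimethylsilyloxy)-N-methoxy-N,2,4,6-tetramethyl-3-(triethylsilyloxy)hept-6-enamide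
Conditions: TBSOTf, 2,6-lutidine, CH2Cl2, −78 °C
Reagents that add atoms: tert-butyldimethylsilyl trifluoromethanesulfonate CC(C)(C)[Si](C)(C)OS(=O)(=O)C(F)(F)F
Why: Silyl ether formation on the liberated allylic alcohol gives two differentiated silyl ethers (TES on the future acetate oxygen, TBS on the future free hydroxyl).

Step 10
Reactants: 13 (2R,3R,4R,5S,E)-7-bromo-5-(tert-butyldimethylsilyloxy)-N-methoxy-N,2,4,6-tetramethyl-3-(triethylsilyloxy)hept-6-enamide; 14 4-methylheptane-3,5-dione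
Product: 15 (8R,9R,10R,11S,E)-13-bromo-11-(tert-butyldimethylsilyloxy)-4,6,8,10,12-pentamethyl-9-(triethylsilyloxy)tridec-12-ene-3,5,7-trione (mixture of C4/C6 epimers and enol forms)
Conditions: 14 (3 equiv), LDA (6 equiv), THF, −78 → 0 °C; then 13, −78 → −30 °C; aq. NH4Cl
Reagents that add atoms: none
Why: Hauser–Harris acylation of the terminal carbanion of the β-diketone dianion by the Weinreb amide; the chelated tetrahedral intermediate should prevent over-addition and keep the α-centre from enolising before the quench.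

Step 11
Reactants: 15 (8R,9R,10R,11S,E)-13-bromo-11-(tert-butyldimethylsilyloxy)-4,6,8,10,12-pentamethyl-9-(triethylsilyloxy)tridec-12-ene-3,5,7-trione
Product: 16 2-[(2R,3R,4R,5S,E)-7-bromo-5-(tert-butyldimethylsilyloxy)-4,6-dimethyl-3-(triethylsilyloxy)hept-6-en-2-yl]-6-ethyl-3,5-dimethyl-4H-pyran-4-one
Conditions: Ph3P, CCl4, THF, rt
Reagents that add atoms: none
Why: Cyclodehydration of the 1,3,5-triketone to the 4-pyranone; both labile methyl centres become sp2 and the near-neutral conditions should spare the adjacent stereocentre and the silyl ethers.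

Step 12
Reactants: 16 2-[(2R,3R,4R,5S,E)-7-bromo-5-(tert-butyldimethylsilyloxy)-4,6-dimethyl-3-(triethylsilyloxy)hept-6-en-2-yl]-6-ethyl-3,5-dimethyl-4H-pyran-4-one
Product: 17 2-[(2R,3R,4R,5S,E)-7-bromo-5-(tert-butyldimethylsilyloxy)-3-hydroxy-4,6-dimethylhept-6-en-2-yl]-6-ethyl-3,5-dimethyl-4H-pyran-4-one
Conditions: PPTS, MeOH/CH2Cl2, 0 °C → rt
Reagents that add atoms: none
Why: Acid-catalysed methanolysis should remove the TES ether selectively, since it is far more labile than the secondary TBS ether.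

Step 13
Reactants: 17 2-[(2R,3R,4R,5S,E)-7-bromo-5-(tert-butyldimethylsilyloxy)-3-hydroxy-4,6-dimethylhept-6-en-2-yl]-6-ethyl-3,5-dimethyl-4H-pyran-4-one
Product: 18 (2R,3R,4R,5S,E)-7-bromo-5-(tert-butyldimethylsilyloxy)-2-(6-ethyl-3,5-dimethyl-4-oxo-4H-pyran-2-yl)-4,6-dimethylhept-6-en-3-yl acetate
Conditions: Ac2O, DMAP, pyridine, CH2Cl2, rt
Reagents that add atoms: acetic anhydride CC(=O)OC(C)=O
Why: DMAP-catalysed acetylation of the only free hydroxyl; the amine bases are too weak to trigger β-elimination next to the pyranone.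

**Right half (steps 14–19)**

Step 14
Reactants: 19 methyl (S)-3-hydroxypentanoate
Product: 20 methyl (2S,3S)-3-hydroxy-2-methylpentanoate
Conditions: LDA (2.2 equiv), THF, −78 → −20 °C; MeI, DMPU, −78 → −20 °C
Reagents that add atoms: iodomethane CI
Why: Fráter–Seebach alkylation; the chelated alkoxide–enolate dianion is methylated anti to the ethyl-bearing carbinol, which should give the anti (2S,3S) product.

Step 15
Reactants: 20 methyl (2S,3S)-3-hydroxy-2-methylpentanoate
Product: 21 methyl (2S,3S)-3-(tert-butyldimethylsilyloxy)-2-methylpentanoate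
Conditions: TBSOTf, 2,6-lutidine, CH2Cl2, −78 °C
Reagents that add atoms: tert-butyldimethylsilyl trifluoromethanesulfonate CC(C)(C)[Si](C)(C)OS(=O)(=O)C(F)(F)F
Why: Silyl ether formation blocks the hydroxyl so that it cannot form hemiketals or dihydropyranones at the triketone stage.

Step 16
Reactants: 21 methyl (2S,3S)-3-(tert-butyldimethylsilyloxy)-2-methylpentanoate
Product: 22 (2S,3S)-3-(tert-butyldimethylsilyloxy)-N-methoxy-N,2-dimethylpentanamide
Conditions: MeONHMe·HCl, i-PrMgCl, THF, −20 → 0 °C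
Reagents that add atoms: N,O-dimethylhydroxylamine hydrochloride CNOC.Cl
Why: Weinreb amide formation from the ester with the magnesium amide, conditions under which α-methyl esters normally keep their configuration.

Step 17
Reactants: 22 (2S,3S)-3-(tert-butyldimethylsilyloxy)-N-methoxy-N,2-dimethylpentanamide; 14 4-methylheptane-3,5-dione
Product: 23 (8S,9S)-9-(tert-butyldimethylsilyloxy)-4,6,8-trimethylundecane-3,5,7-trione (mixture of C4/C6 epimers and enol forms)
Conditions: 14 (3 equiv), LDA (6 equiv), THF, −78 → 0 °C; then 22, −78 → −30 °C; aq. NH4Cl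
Reagents that add atoms: none
Why: Same Hauser–Harris dianion acylation as step 10, here on a smaller and less hindered amide.

Step 18
Reactants: 23 (8S,9S)-9-(tert-butyldimethylsilyloxy)-4,6,8-trimethylundecane-3,5,7-trione
Product: 24 2-[(2S,3S)-3-(tert-butyldimethylsilyloxy)pentan-2-yl]-6-ethyl-3,5-dimethyl-4H-pyran-4-one
Conditions: Ph3P, CCl4, THF, rt
Reagents that add atoms: none
Why: Triketone cyclodehydration to the 4-pyranone as in step 11.

Step 19
Reactants: 24 2-[(2S,3S)-3-(tert-butyldimethylsilyloxy)pentan-2-yl]-6-ethyl-3,5-dimethyl-4H-pyran-4-one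
Product: 25 2-(1-chloroethyl)-6-[(2S,3S)-3-(tert-butyldimethylsilyloxy)pentan-2-yl]-3,5-dimethyl-4H-pyran-4-one (both epimers at the C–Cl carbon)
Conditions: LiHMDS (1.1 equiv), THF, −78 °C; then added to C2Cl6 (3 equiv), THF, −78 °C
Reagents that add atoms: hexachloroethane ClC(Cl)(Cl)C(Cl)(Cl)Cl
Why: Vinylogous enolate formation at the ethyl CH2 followed by electrophilic chlorination; the methine on the other arm should be spared because enolisation there would force a substituent against the C5 methyl (A1,3 strain), and the configuration at the new carbon is irrelevant for step 20.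

**Union and end game (steps 20–21)**

Step 20
Reactants: 18 (2R,3R,4R,5S,E)-7-bromo-5-(tert-butyldimethylsilyloxy)-2-(6-ethyl-3,5-dimethyl-4-oxo-4H-pyran-2-yl)-4,6-dimethylhept-6-en-3-yl acetate; 25 2-(1-chloroethyl)-6-[(2S,3S)-3-(tert-butyldimethylsilyloxy)pentan-2-yl]-3,5-dimethyl-4H-pyran-4-one
Product: 26 (2R,3R,4R,5S,6E,8R)-5-(tert-butyldimethylsilyloxy)-8-{6-[(2S,3S)-3-(tert-butyldimethylsilyloxy)pentan-2-yl]-3,5-dimethyl-4-oxo-4H-pyran-2-yl}-2-(6-ethyl-3,5-dimethyl-4-oxo-4H-pyran-2-yl)-4,6-dimethylnon-6-en-3-yl acetate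
Conditions: NiCl2·dme (10 mol %), cyclopropane-1,1-diyl-bridged indanyl bis(oxazoline) (11 mol %), Mn powder (3 equiv), NaI (0.5 equiv), DMA, 0 °C
Reagents that add atoms: none
Why: Ni(0) inserts into the alkenyl C–Br bond of 18 with retention of the E geometry, while the C–Cl bond of 25 (activated as the iodide by NaI) is cleaved by halogen abstraction to a planar radical on the exocyclic carbon, delocalised into the C2=C3–C4=O unit of the pyranone; capture of this radical by the ligated alkenylnickel(II) and reductive elimination from Ni(III) form the C(sp2)–C(sp3) bond, and Mn returns nickel to the low-valent state. The closest known reaction type is the nickel/bis(oxazoline)-catalysed asymmetric reductive cross-coupling of alkenyl bromides with secondary benzylic chlorides. No ring is closed. The one new stereocentre is set by the chiral ligand (catalyst control, convergent for both chloride epimers); the resident centres are remote (the silyloxy carbon two atoms from the reacting alkenyl carbon, and the centre across the pyranone ring), and the ligand antipode is chosen to deliver R. The step needs cross- over homo-coupling, secured by the different activation modes of the sp2 bromide (two-electron) and the sp3 chloride (radical); it needs bonding at the exocyclic carbon and not at ring C3, secured because C3 is fully substituted and attack there would break the pyranone conjugation; and it needs retention of alkene geometry, which is inherent in the alkenylnickel pathway.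

Step 21
Reactants: 26 (2R,3R,4R,5S,6E,8R)-5-(tert-butyldimethylsilyloxy)-8-{6-[(2S,3S)-3-(tert-butyldimethylsilyloxy)pentan-2-yl]-3,5-dimethyl-4-oxo-4H-pyran-2-yl}-2-(6-ethyl-3,5-dimethyl-4-oxo-4H-pyran-2-yl)-4,6-dimethylnon-6-en-3-yl acetate
Product: 27 (2R,3R,4S,5S,6E,8R)-2-(6-ethyl-3,5-dimethyl-4-oxo-4H-pyran-2-yl)-5-hydroxy-8-{6-[(2S,3S)-3-hydroxypentan-2-yl]-3,5-dimethyl-4-oxo-4H-pyran-2-yl}-4,6-dimethylnon-6-en-3-yl acetate (CNP0290537.1)
Conditions: HF·pyridine, pyridine, THF, 0 °C → rt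
Reagents that add atoms: none
Why: Fluoride-mediated cleavage of both TBS ethers under buffered, mildly acidic conditions, under which the acetate should neither migrate to the 1,3-related hydroxyl nor eliminate.

**Compound list**

1 | (R)-4-benzyl-3-propionyloxazolidin-2-one | CCC(=O)N1[C@H](Cc2ccccc2)COC1=O | starting material
2 | propanal | CCC=O | starting material
3 | (R)-4-benzyl-3-[(2R,3S)-3-hydroxy-2-methylpentanoyl]oxazolidin-2-one | O=C1OC[C@@H](Cc2ccccc2)N1C(=O)[C@H](C)[C@@H](O)CC | intermediate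
4 | (R)-4-benzyl-3-[(R)-2-methyl-3-oxopentanoyl]oxazolidin-2-one | O=C1OC[C@@H](Cc2ccccc2)N1C(=O)[C@H](C)C(=O)CC | intermediate
5 | prop-2-yn-1-ol | C#CCO | starting material
6 | (E)-3-bromo-2-methylprop-2-en-1-ol | OC/C(C)=C/Br | intermediate
7 | (E)-3-bromo-2-methylprop-2-enal | O=C/C(C)=C/Br | intermediate
8 | (R)-4-benzyl-3-[(2R,4S,5S,E)-7-bromo-5-hydroxy-2,4,6-trimethyl-3-oxohept-6-enoyl]oxazolidin-2-one | O=C1OC[C@@H](Cc2ccccc2)N1C(=O)[C@H](C)C(=O)[C@@H](C)[C@H](O)/C(C)=C/Br | intermediate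
9 | (R)-4-benzyl-3-[(2R,3R,4R,5S,E)-7-bromo-3,5-dihydroxy-2,4,6-trimethylhept-6-enoyl]oxazolidin-2-one | O=C1OC[C@@H](Cc2ccccc2)N1C(=O)[C@H](C)[C@H](O)[C@@H](C)[C@H](O)/C(C)=C/Br | intermediate
10 | (3R,4R,5R,6S)-6-[(E)-1-bromoprop-1-en-2-yl]-4-hydroxy-3,5-dimethyltetrahydro-2H-pyran-2-one | O=C1[C@H](C)[C@H](O)[C@@H](C)[C@H](O1)/C(C)=C/Br | intermediate
11 | (3R,4R,5S,6S)-6-[(E)-1-bromoprop-1-en-2-yl]-3,5-dimethyl-4-(triethylsilyloxy)tetrahydro-2H-pyran-2-one | O=C1[C@H](C)[C@H](O[Si](CC)(CC)CC)[C@@H](C)[C@H](O1)/C(C)=C/Br | intermediate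
12 | (2R,3R,4S,5S,E)-7-bromo-5-hydroxy-N-methoxy-N,2,4,6-tetramethyl-3-(triethylsilyloxy)hept-6-enamide | CON(C)C(=O)[C@H](C)[C@H](O[Si](CC)(CC)CC)[C@@H](C)[C@H](O)/C(C)=C/Br | intermediate
13 | (2R,3R,4R,5S,E)-7-bromo-5-(tert-butyldimethylsilyloxy)-N-methoxy-N,2,4,6-tetramethyl-3-(triethylsilyloxy)hept-6-enamide | CON(C)C(=O)[C@H](C)[C@H](O[Si](CC)(CC)CC)[C@@H](C)[C@H](O[Si](C)(C)C(C)(C)C)/C(C)=C/Br | intermediate
14 | 4-methylheptane-3,5-dione | CCC(=O)C(C)C(=O)CC | starting material
15 | (8R,9R,10R,11S,E)-13-bromo-11-(tert-butyldimethylsilyloxy)-4,6,8,10,12-pentamethyl-9-(triethylsilyloxy)tridec-12-ene-3,5,7-trione | CCC(=O)C(C)C(=O)C(C)C(=O)[C@H](C)[C@H](O[Si](CC)(CC)CC)[C@@H](C)[C@H](O[Si](C)(C)C(C)(C)C)/C(C)=C/Br | intermediate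
16 | 2-[(2R,3R,4R,5S,E)-7-bromo-5-(tert-butyldimethylsilyloxy)-4,6-dimethyl-3-(triethylsilyloxy)hept-6-en-2-yl]-6-ethyl-3,5-dimethyl-4H-pyran-4-one | CCc1oc([C@H](C)[C@H](O[Si](CC)(CC)CC)[C@@H](C)[C@H](O[Si](C)(C)C(C)(C)C)/C(C)=C/Br)c(C)c(=O)c1C | intermediate
17 | 2-[(2R,3R,4R,5S,E)-7-bromo-5-(tert-butyldimethylsilyloxy)-3-hydroxy-4,6-dimethylhept-6-en-2-yl]-6-ethyl-3,5-dimethyl-4H-pyran-4-one | CCc1oc([C@H](C)[C@H](O)[C@@H](C)[C@H](O[Si](C)(C)C(C)(C)C)/C(C)=C/Br)c(C)c(=O)c1C | intermediate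
18 | (2R,3R,4R,5S,E)-7-bromo-5-(tert-butyldimethylsilyloxy)-2-(6-ethyl-3,5-dimethyl-4-oxo-4H-pyran-2-yl)-4,6-dimethylhept-6-en-3-yl acetate | CCc1oc([C@H](C)[C@H](OC(C)=O)[C@@H](C)[C@H](O[Si](C)(C)C(C)(C)C)/C(C)=C/Br)c(C)c(=O)c1C | intermediate
19 | methyl (S)-3-hydroxypentanoate | CC[C@H](O)CC(=O)OC | starting material
20 | methyl (2S,3S)-3-hydroxy-2-methylpentanoate | CC[C@H](O)[C@H](C)C(=O)OC | intermediate
21 | methyl (2S,3S)-3-(tert-butyldimethylsilyloxy)-2-methylpentanoate | CC[C@H](O[Si](C)(C)C(C)(C)C)[C@H](C)C(=O)OC | intermediate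
22 | (2S,3S)-3-(tert-butyldimethylsilyloxy)-N-methoxy-N,2-dimethylpentanamide | CC[C@H](O[Si](C)(C)C(C)(C)C)[C@H](C)C(=O)N(C)OC | intermediate
23 | (8S,9S)-9-(tert-butyldimethylsilyloxy)-4,6,8-trimethylundecane-3,5,7-trione | CCC(=O)C(C)C(=O)C(C)C(=O)[C@@H](C)[C@@H](O[Si](C)(C)C(C)(C)C)CC | intermediate
24 | 2-[(2S,3S)-3-(tert-butyldimethylsilyloxy)pentan-2-yl]-6-ethyl-3,5-dimethyl-4H-pyran-4-one | CCc1oc([C@@H](C)[C@@H](O[Si](C)(C)C(C)(C)C)CC)c(C)c(=O)c1C | intermediate
25 | 2-(1-chloroethyl)-6-[(2S,3S)-3-(tert-butyldimethylsilyloxy)pentan-2-yl]-3,5-dimethyl-4H-pyran-4-one (C–Cl epimers) | CC(Cl)c1oc([C@@H](C)[C@@H](O[Si](C)(C)C(C)(C)C)CC)c(C)c(=O)c1C | intermediate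
26 | (2R,3R,4R,5S,6E,8R)-5-(tert-butyldimethylsilyloxy)-8-{6-[(2S,3S)-3-(tert-butyldimethylsilyloxy)pentan-2-yl]-3,5-dimethyl-4-oxo-4H-pyran-2-yl}-2-(6-ethyl-3,5-dimethyl-4-oxo-4H-pyran-2-yl)-4,6-dimethylnon-6-en-3-yl acetate | CCc1oc([C@H](C)[C@H](OC(C)=O)[C@@H](C)[C@H](O[Si](C)(C)C(C)(C)C)/C(C)=C/[C@@H](C)c2oc([C@@H](C)[C@@H](O[Si](C)(C)C(C)(C)C)CC)c(C)c(=O)c2C)c(C)c(=O)c1C | intermediate
27 | (2R,3R,4S,5S,6E,8R)-2-(6-ethyl-3,5-dimethyl-4-oxo-4H-pyran-2-yl)-5-hydroxy-8-{6-[(2S,3S)-3-hydroxypentan-2-yl]-3,5-dimethyl-4-oxo-4H-pyran-2-yl}-4,6-dimethylnon-6-en-3-yl acetate | CCc1oc([C@H](C)[C@H](OC(C)=O)[C@@H](C)[C@H](O)/C(C)=C/[C@@H](C)c2oc([C@@H](C)[C@@H](O)CC)c(C)c(=O)c2C)c(C)c(=O)c1C | target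

**Totals.** Total step count: 21. Longest linear sequence: 13 steps (1, 2, 5–13, 20, 21, from compound 1).

**Steps most likely to fail**

Step 20. The hindered pyranone-stabilised radical may be reduced further to a manganese dienolate (loss of chloride without coupling), the partners may homocouple, or facial discrimination at the crowded centre may be poor. The fallback sets out from 25 and 18 and comes back at 26. Chloride 25 would be converted with zinc dust and LiCl in THF into 1-{6-[(2S,3S)-3-(tert-butyldimethylsilyloxy)pentan-2-yl]-3,5-dimethyl-4-oxo-4H-pyran-2-yl}ethylzinc chloride F1, a Reformatsky-type vinylogous zinc enolate. A palladium-catalysed Negishi coupling of F1 with bromide 18 (Pd2(dba)3, SPhos, THF, rt) would then form the same bond by a two-electron pathway. Without catalyst control it should give 26 together with its epimer at the new methine, the (8S)-epimer of 26 F2, which would be removed by preparative HPLC.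

Step 10. Attack of the secondary carbanion on the α-branched amide may be slow enough that proton transfer, or base-induced loss of HBr from the alkenyl bromide, competes. The fallback sets out from 13 and comes back at 15. Amide 13 would be reduced (DIBAL-H, THF, −78 °C) to (2R,3R,4R,5S,E)-7-bromo-5-(tert-butyldimethylsilyloxy)-2,4,6-trimethyl-3-(triethylsilyloxy)hept-6-enal F3. The far more electrophilic aldehyde would take up the dianion of 14 at −78 °C to give 13-bromo-11-(tert-butyldimethylsilyloxy)-7-hydroxy-4,6,8,10,12-pentamethyl-9-(triethylsilyloxy)tridec-12-ene-3,5-dione F4 as a diastereomer mixture. Dess–Martin oxidation (NaHCO3, CH2Cl2) would converge this on triketone 15. The same detour is available for step 17.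

Step 19. The monochloride is more acidic than 24, so proton exchange with unreacted anion may lead to double chlorination, and chlorine transfer to the hindered anion may be slow. The fallback sets out from 24 and comes back at 25. The lithium vinylogous enolate of 24 would be hydroxylated with 3-phenyl-2-(phenylsulfonyl)oxaziridine to 2-(1-hydroxyethyl)-6-[(2S,3S)-3-(tert-butyldimethylsilyloxy)pentan-2-yl]-3,5-dimethyl-4H-pyran-4-one F5 (carbinol epimers). An Appel reaction (Ph3P, CCl4, CH2Cl2) would then give chloride 25.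

**Further compounds**

F1 | step 20 | 1-{6-[(2S,3S)-3-(tert-butyldimethylsilyloxy)pentan-2-yl]-3,5-dimethyl-4-oxo-4H-pyran-2-yl}ethylzinc chloride | CC([Zn]Cl)c1oc([C@@H](C)[C@@H](O[Si](C)(C)C(C)(C)C)CC)c(C)c(=O)c1C
F2 | step 20 | (8S)-epimer of 26 | CCc1oc([C@H](C)[C@H](OC(C)=O)[C@@H](C)[C@H](O[Si](C)(C)C(C)(C)C)/C(C)=C/[C@H](C)c2oc([C@@H](C)[C@@H](O[Si](C)(C)C(C)(C)C)CC)c(C)c(=O)c2C)c(C)c(=O)c1C
F3 | step 10 | (2R,3R,4R,5S,E)-7-bromo-5-(tert-butyldimethylsilyloxy)-2,4,6-trimethyl-3-(triethylsilyloxy)hept-6-enal | O=C[C@H](C)[C@H](O[Si](CC)(CC)CC)[C@@H](C)[C@H](O[Si](C)(C)C(C)(C)C)/C(C)=C/Br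
F4 | step 10 | 13-bromo-11-(tert-butyldimethylsilyloxy)-7-hydroxy-4,6,8,10,12-pentamethyl-9-(triethylsilyloxy)tridec-12-ene-3,5-dione | CCC(=O)C(C)C(=O)C(C)C(O)[C@H](C)[C@H](O[Si](CC)(CC)CC)[C@@H](C)[C@H](O[Si](C)(C)C(C)(C)C)/C(C)=C/Br
F5 | step 19 | 2-(1-hydroxyethyl)-6-[(2S,3S)-3-(tert-butyldimethylsilyloxy)pentan-2-yl]-3,5-dimethyl-4H-pyran-4-one | CC(O)c1oc([C@@H](C)[C@@H](O[Si](C)(C)C(C)(C)C)CC)c(C)c(=O)c1C
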